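**Plan**

1. Retrosynthesis: the core is cut first at C1–C7 (C1 = carbinol carbon of the cyclohexane, C7 = its CH2O carbon, which keeps the fragment 2 ester), then at the C=C and the O–CH2 ester bond of the seven-membered lactone, then at C1–C2 and C3–C4 of the cyclohexane (Diels–Alder). Fragment 2 is cut at C2′–CO2H (radical decarboxylation with allylic transposition), at its side-chain C=C, and at the same two Diels–Alder bonds.
2. Forward: one silyloxydiene and the two enantiomers of 5-menthyloxyfuran-2(5H)-one give the enantiomeric cis-fused cyclohexene lactone acetals 5 and 20. Compound 5 is taken to the fragment 2 acid and its (acyloxy)methyl pinacol boronate 18; compound 20 to the allylic benzoate acid 24.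
3. Enabling feature: C1 is a fully substituted carbinol carbon whose only exocyclic carbon, C7, is an O-acylated CH2. That is the array left when an (acyloxy)methyl group shifts from boron to an oxygen-bearing carbon. In the cyclohexene precursor C1–H is allylic to C5=C6 and next to the C2 carboxyl, so it can be lithiated; 18 and 24 are therefore joined by lithiation–borylation–oxidation.
4. The seven-membered lactone ring is closed afterwards by O-alkylation of the C2 carboxyl and ring-closing metathesis onto the C3 vinyl group. C5=C6, needed only for the lithiation, is reduced with diimide, and fluoride removes the silyl groups.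
5. Stereochemistry: C2, C3, C4 (and C3′, C4′) come from the endo Diels–Alder reaction anti to the menthyloxy group. C1 comes from Mitsunobu inversion of the Diels–Alder carbinol followed by the stereospecific 1,2-shift. The enoate geometries come from the ring (core) and from the Horner–Wadsworth–Emmons reaction (fragment 2).

Key step: step 21

Remark (locants): in the core, C1 is the carbinol carbon, C2 the carbon bearing the lactone carbonyl, C3 the carbon bearing CH=, C4 the isopropyl carbon, C5 and C6 the ring CH2 groups, C7 the CH2O carbon on C1. Primed numbers are the corresponding ring atoms of fragment 2 (C1′ bears CH2OH, C3′ the side chain, C4′ isopropyl). "Cis/trans" refers to the cyclohexane ring; absolute configurations are those of the SMILES.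

Remark (assumption): both enantiomers of 5-menthyloxyfuran-2(5H)-one (4 and 19) are taken as commercial; each is otherwise one acetalization from 5-hydroxyfuran-2(5H)-one and the respective menthol.

**Diene**

Step 1
Reactants: 1 3-methylbutanal
Product: 2 (2E)-5-methylhex-2-enal
Conditions: Ph3P=CHCHO, toluene, 80 °C
Reagents that add atoms: (triphenylphosphoranylidene)acetaldehyde, O=CC=P(c1ccccc1)(c1ccccc1)c1ccccc1
Why: Wittig olefination with the stabilized formyl ylide homologates the aldehyde by two carbons and should give the E-enal.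

Step 2
Reactants: 2 (2E)-5-methylhex-2-enal
Product: 3 (1E,3E)-1-(tert-butyldimethylsilyloxy)-5-methylhexa-1,3-diene
Conditions: TBSOTf, Et3N, Et2O, 0 °C to rt
Reagents that add atoms: tert-butyldimethylsilyl trifluoromethanesulfonate, CC(C)(C)[Si](C)(C)OS(=O)(=O)C(F)(F)F
Why: Soft enolization (γ-deprotonation of the O-silylated enal) gives the silyl dienol ether; only the (1E,3E) isomer can reach the s-cis geometry needed later, so minor isomers are spectators.

**Fragment 2 (boronate 18)**

Step 3
Reactants: 3 (1E,3E)-1-(tert-butyldimethylsilyloxy)-5-methylhexa-1,3-diene; 4 (5R)-5-[(1R,2S,5R)-menthyloxy]furan-2(5H)-one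
Product: 5 Diels–Alder adduct of the fragment 2 series, (3R,3aR,4R,7S,7aR)-7-(tert-butyldimethylsilyloxy)-4-isopropyl-3-[(1R,2S,5R)-menthyloxy]-3a,4,7,7a-tetrahydroisobenzofuran-1(3H)-one
Conditions: toluene, 110 °C, sealed tube, BHT (cat.)
Reagents that add atoms: none
Why: Thermal Diels–Alder reaction: the silyloxy-bearing diene terminus bonds to the lactone α-carbon, the lactone is endo, and the diene adds anti to the menthyloxy group, which sets C1′, C2′, C3′ and C4′ all-cis in the absolute sense shown.

Step 4
Reactants: 5 Diels–Alder adduct of the fragment 2 series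
Product: 6 saturated silyl ether (5 with C5′=C6′ hydrogenated)
Conditions: H2 (1 atm), 10% Pd/C, EtOAc, rt
Reagents that add atoms: none
Why: Heterogeneous hydrogenation of the only C=C; no stereocenter is formed.

Step 5
Reactants: 6 saturated silyl ether
Product: 7 saturated hydroxy lactone acetal (C1′–OH cis to the lactone)
Conditions: HF·pyridine, THF, 0 °C to rt
Reagents that add atoms: none
Why: Fluoride desilylation under non-basic conditions avoids β-elimination of the β-oxygenated lactone.

Step 6
Reactants: 7 saturated hydroxy lactone acetal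
Product: 8 keto lactone acetal (C1′ ketone, cis-fused)
Conditions: Dess–Martin periodinane, CH2Cl2, rt
Reagents that add atoms: none
Why: Dess–Martin oxidation of the secondary alcohol; C2′ becomes epimerizable, but that center is destroyed in step 10.

Step 7
Reactants: 8 keto lactone acetal
Product: 9 exocyclic methylene lactone acetal (C1′=CH2)
Conditions: Zn, CH2Br2, TiCl4, THF/CH2Cl2, 0 °C to rt
Reagents that add atoms: dibromomethane, BrCBr
Why: Takai–Lombardo methylenation is non-basic and ketone-selective, so the enolizable β-keto lactone is methylenated at C1′ without touching the lactone.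

Step 8
Reactants: 9 exocyclic methylene lactone acetal
Product: 10 hydroxy lactone (ring tautomer of the C2′ acid / C3′ aldehyde; lactol carbon as anomer mixture)
Conditions: 1 M HCl, THF, 40 °C
Reagents that add atoms: water, O
Why: Acid hydrolysis of the acylal-type menthyl acetal releases menthol; the lactol stereocenter is inconsequential.

Step 9
Reactants: 10 hydroxy lactone
Product: 11 acid with side chain: C2′–CO2H, C1′=CH2, C3′–CH=C(CO2Et)CH2OPMB (E), C3′/C4′ cis
Conditions: NaH (2.2 equiv), 4-MeOC6H4CH2OH, THF, 0 °C; ethyl 2-(diethoxyphosphoryl)acrylate, 0 °C; then 10, 0 °C to rt; dilute HCl work-up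
Reagents that add atoms: ethyl 2-(diethoxyphosphoryl)acrylate, CCOC(=O)C(=C)P(=O)(OCC)OCC; 4-methoxybenzyl alcohol, COc1ccc(CO)cc1
Why: Tandem oxa-Michael/Horner–Wadsworth–Emmons reaction: the alkoxide adds to the vinylphosphonate and the resulting stabilized phosphonate anion olefinates the aldehyde tautomer, placing the ester trans to C3′ (E) as usual for α-substituted phosphonoacetates.

Step 10
Reactants: 11 acid with side chain
Product: 13 allylic alkoxyamine (C1′=C2′, C7′–O–N-tetramethylpiperidine), via Barton ester 12 (not isolated)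
Conditions: 2-mercaptopyridine N-oxide, DCC, DMAP (cat.), CH2Cl2, 0 °C, dark; then TEMPO, visible light, rt
Reagents that add atoms: TEMPO, CC1(C)CCCC(C)(C)N1[O]
Why: Barton decarboxylation gives a C2′ radical delocalized over C2′–C1′–C7′, and the persistent nitroxyl should couple at the unhindered primary terminus C7′, which removes the C2′ carboxyl, creates the C1′=C2′ alkene and oxygenates C7′ in one operation.

Step 11
Reactants: 13 allylic alkoxyamine
Product: 14 allylic alcohol (C7′–OH, side chain OPMB, ethyl ester)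
Conditions: Zn, AcOH/THF/H2O, 50 °C
Reagents that add atoms: none
Why: Reductive N–O cleavage of the alkoxyamine by zinc in acetic acid.

Step 12
Reactants: 14 allylic alcohol
Product: 15 diol ethyl ester
Conditions: DDQ, CH2Cl2/pH 7 buffer, 0 °C
Reagents that add atoms: none
Why: Oxidative cleavage of the 4-methoxybenzyl ether via its benzylic oxocarbenium ion.

Step 13
Reactants: 15 diol ethyl ester
Product: 16 bis(tert-butyldimethylsilyl) ether ethyl ester
Conditions: TBSCl, imidazole, DMF, rt
Reagents that add atoms: tert-butyldimethylsilyl chloride, CC(C)(C)[Si](C)(C)Cl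
Why: Silylation of both primary allylic alcohols.

Step 14
Reactants: 16 bis(tert-butyldimethylsilyl) ether ethyl ester
Product: 17 fragment 2 acid, (E)-2-(silyloxymethyl)-3-[cis-6-isopropyl-3-(silyloxymethyl)cyclohex-2-enyl]acrylic acid
Conditions: LiOH, THF/MeOH/H2O, 40 °C; then dilute HCl to pH 4
Reagents that add atoms: lithium hydroxide, [Li+].[OH-]
Why: Saponification of the ethyl enoate; the primary silyl ethers tolerate hydroxide at this temperature.

Step 15
Reactants: 17 fragment 2 acid
Product: 18 (acyloxy)methyl pinacol boronate of the fragment 2 acid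
Conditions: ICH2B(pin), Cs2CO3, DMF, rt
Reagents that add atoms: 2-(iodomethyl)-4,4,5,5-tetramethyl-1,3,2-dioxaborolane, ICB1OC(C)(C)C(C)(C)O1
Why: O-alkylation of the caesium carboxylate by the α-iodo boronic ester (substitution at the α-boryl carbon) gives the (acyloxy)methyl boronate.

**Core partner (acid 24)**

Step 16
Reactants: 3 (1E,3E)-1-(tert-butyldimethylsilyloxy)-5-methylhexa-1,3-diene; 19 (5S)-5-[(1S,2R,5S)-menthyloxy]furan-2(5H)-one
Product: 20 Diels–Alder adduct of the core series, (3S,3aS,4S,7R,7aS)-7-(tert-butyldimethylsilyloxy)-4-isopropyl-3-[(1S,2R,5S)-menthyloxy]-3a,4,7,7a-tetrahydroisobenzofuran-1(3H)-one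
Conditions: toluene, 110 °C, sealed tube, BHT (cat.)
Reagents that add atoms: none
Why: The same endo, anti-selective Diels–Alder reaction with the enantiomeric dienophile sets C2, C3 and C4 of the core (and a temporary C1 carbinol center) all-cis.

Step 17
Reactants: 20 Diels–Alder adduct of the core series
Product: 21 allylic alcohol (C1–OH cis to the lactone, C5=C6 retained)
Conditions: HF·pyridine, THF, 0 °C to rt
Reagents that add atoms: none
Why: Non-basic fluoride desilylation of the allylic silyl ether.

Step 18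
Reactants: 21 allylic alcohol
Product: 22 allylic 2,4,6-triisopropylbenzoate (C1–O now trans to the lactone)
Conditions: 2,4,6-(iPr)3C6H2CO2H, PPh3, DIAD, toluene, 0 °C to rt
Reagents that add atoms: 2,4,6-triisopropylbenzoic acid, CC(C)c1cc(C(C)C)c(C(=O)O)c(C(C)C)c1
Why: Mitsunobu esterification: the carboxylate attacks the activated allylic carbinol from the open face by SN2, inverting C1 so that C1–H ends up on the face of the C2, C3 and C4 substituents.

Step 19
Reactants: 22 allylic 2,4,6-triisopropylbenzoate
Product: 23 hydroxy lactone (ring tautomer of the C2 acid / C3 aldehyde; lactol carbon as anomer mixture)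
Conditions: 1 M HCl, THF, 40 °C
Reagents that add atoms: water, O
Why: Acid hydrolysis of the acylal-type menthyl acetal; the hindered benzoate is inert to dilute acid.

Step 20
Reactants: 23 hydroxy lactone
Product: 24 vinyl acid: C1–O-triisopropylbenzoyl (trans to CO2H), C2–CO2H, C3–vinyl and C4–isopropyl all cis, C5=C6
Conditions: KN(SiMe3)2 (1 equiv), THF, −78 °C; then Ph3P=CH2 (from Ph3PCH3Br and KN(SiMe3)2), −78 to 0 °C; dilute HCl work-up
Reagents that add atoms: methyltriphenylphosphonium bromide, C[P+](c1ccccc1)(c1ccccc1)c1ccccc1.[Br-]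
Why: Wittig methylenation of the aldehyde tautomer; the carboxylate formed first protects C2–H from enolization and hence from β-elimination of the benzoate.

**Union and endgame**

Step 21
Reactants: 24 vinyl acid; 18 (acyloxy)methyl pinacol boronate of the fragment 2 acid
Product: 28 hydroxy acid: C1(OH)(C7H2–O–acyl of fragment 2) with C7 cis to the C2 carboxyl, via lithiated benzoate 25 (not isolated), via boronate complex 26 (not isolated), via tertiary boronic ester 27 (not isolated)
Conditions: n-BuLi (1.0 equiv), Et2O, −78 °C; s-BuLi (1.3 equiv), TMEDA, −78 °C; 18, −78 °C; MgBr2·OEt2, −78 °C to rt; then NaBO3·4H2O, THF/H2O, rt; dilute HCl to pH 4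
Reagents that add atoms: sodium perborate, O=BO[O-].[Na+]
Why: Proposed new method: the benzoate carbonyl and the neighbouring C2 carboxylate direct s-BuLi to the allylic C1–H; the C1–Li species 25 takes up the boron of 18 on the lithium-bearing face with retention to give ate complex 26, and the (acyloxy)methyl group then migrates from boron to C1 antiperiplanar to the departing triisopropylbenzoate (1,2-metallate rearrangement), so that oxidation of 27 with retention leaves oxygen where the C–O bond was and C7 where the C–H bond was. The closest known reaction type is the lithiation–borylation of secondary allylic and benzylic carbamates or hindered benzoates with boronic esters, which gives tertiary boronic esters and, after oxidation, tertiary alcohols; new here are the cyclic allylic substrate carrying a free carboxylate and the (acyloxy)methyl migrating group. No ring is closed. The one new stereocenter, C1, is controlled by the C1 configuration installed in step 18 (retention at lithiation and borylation, inversion in the 1,2-shift) and not by approach to a trigonal carbon, which would put C7 on the open face, trans to the C2, C3 and C4 substituents. The step needs borylation at C1 and not at the γ-terminus C5, and migration of C7 to C1 instead of C1 to C7 with loss of the fragment 2 carboxylate; the isopropyl-flanked C5, lithium chelation at C1 by the ester carbonyl and the carboxylate, and the much better leaving ability of a tertiary allylic benzoate than of a primary carboxylate on the boron-bound carbon (helped by MgBr2) should secure both.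

Step 22
Reactants: 29 2-(bromomethyl)acrylic acid
Product: 30 2-(trimethylsilyl)ethyl 2-(bromomethyl)acrylate
Conditions: Me3SiCH2CH2OH, DCC, DMAP (cat.), CH2Cl2, 0 °C
Reagents that add atoms: 2-(trimethylsilyl)ethanol, C[Si](C)(C)CCO
Why: Steglich esterification gives the fluoride-labile ester of the allylic bromide.

Step 23
Reactants: 28 hydroxy acid; 30 2-(trimethylsilyl)ethyl 2-(bromomethyl)acrylate
Product: 31 diene ester: C2–CO2CH2C(=CH2)CO2CH2CH2SiMe3, C3–vinyl
Conditions: KHCO3, DMF, 0 °C to rt
Reagents that add atoms: none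
Why: O-alkylation of the carboxylate by the allylic bromide (SN2 and SN2′ give the same ester); the tertiary alcohol does not compete.

Step 24
Reactants: 31 diene ester
Product: 32 cis-fused seven-membered lactone (C5=C6 still present)
Conditions: Hoveyda–Grubbs second-generation catalyst RuCl2(H2IMes)(=CH-C6H4-2-OiPr) (10 mol %), toluene (2 mM), 80 °C
Reagents that add atoms: none
Why: Ring-closing metathesis between the C3 vinyl group and the 1,1-disubstituted acrylate alkene closes the seven-membered lactone; the ring fixes the enoate geometry (CH2O cis to C3), and the cyclohexene and trisubstituted alkenes are poor metathesis partners.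

Step 25
Reactants: 32 cis-fused seven-membered lactone
Product: 33 protected target (C5–C6 saturated; two silyl ethers, trimethylsilylethyl ester)
Conditions: 2-O2NC6H4SO2NHNH2, Et3N, CH2Cl2, rt
Reagents that add atoms: none
Why: Diimide reduction: the cis-disubstituted ring alkene should be reduced well ahead of the three trisubstituted, partly conjugated alkenes.

Step 26
Reactants: 33 protected target
Product: 34 target CNP0361406.12
Conditions: Bu4NF, AcOH, THF, 0 °C to rt
Reagents that add atoms: none
Why: Buffered fluoride cleaves both silyl ethers and fragments the 2-(trimethylsilyl)ethyl ester, leaving lactone, ester and tertiary alcohol untouched.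

**Compound list**

1 | 3-methylbutanal | CC(C)CC=O | starting material
2 | (2E)-5-methylhex-2-enal | CC(C)C/C=C/C=O | intermediate
3 | (1E,3E)-1-(tert-butyldimethylsilyloxy)-5-methylhexa-1,3-diene | CC(C)/C=C/C=C/O[Si](C)(C)C(C)(C)C | intermediate
4 | (5R)-5-[(1R,2S,5R)-menthyloxy]furan-2(5H)-one | O=C1C=C[C@H](O[C@@H]2C[C@H](C)CC[C@H]2C(C)C)O1 | starting material
5 | Diels–Alder adduct, fragment 2 series (3R,3aR,4R,7S,7aR; all-cis, cis-fused) | CC(C)[C@@H]1C=C[C@H](O[Si](C)(C)C(C)(C)C)[C@@H]2C(=O)O[C@@H](O[C@@H]3C[C@H](C)CC[C@H]3C(C)C)[C@H]12 | intermediate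
6 | saturated silyl ether (5 with C5′–C6′ hydrogenated) | CC(C)[C@@H]1CC[C@H](O[Si](C)(C)C(C)(C)C)[C@@H]2C(=O)O[C@@H](O[C@@H]3C[C@H](C)CC[C@H]3C(C)C)[C@H]12 | intermediate
7 | saturated hydroxy lactone acetal (C1′–OH cis) | CC(C)[C@@H]1CC[C@H](O)[C@@H]2C(=O)O[C@@H](O[C@@H]3C[C@H](C)CC[C@H]3C(C)C)[C@H]12 | intermediate
8 | keto lactone acetal (C1′ ketone) | CC(C)[C@@H]1CCC(=O)[C@@H]2C(=O)O[C@@H](O[C@@H]3C[C@H](C)CC[C@H]3C(C)C)[C@H]12 | intermediate
9 | exocyclic methylene lactone acetal | CC(C)[C@@H]1CCC(=C)[C@@H]2C(=O)O[C@@H](O[C@@H]3C[C@H](C)CC[C@H]3C(C)C)[C@H]12 | intermediate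
10 | hydroxy lactone (lactol anomer mixture), fragment 2 series | CC(C)[C@@H]1CCC(=C)[C@@H]2C(=O)OC(O)[C@H]12 | intermediate
11 | C2′ acid with C1′=CH2 and (E)-CH=C(CO2Et)CH2OPMB side chain | CCOC(=O)/C(=C/[C@H]1[C@@H](C(=O)O)C(=C)CC[C@H]1C(C)C)COCc1ccc(OC)cc1 | intermediate
12 | Barton ester of 11 (O-acyl N-hydroxypyridine-2-thione) | CCOC(=O)/C(=C/[C@H]1[C@@H](C(=O)ON2C=CC=CC2=S)C(=C)CC[C@H]1C(C)C)COCc1ccc(OC)cc1 | intermediate (not isolated)
13 | allylic alkoxyamine (C7′–O–N-2,2,6,6-tetramethylpiperidine) | CCOC(=O)/C(=C/[C@H]1C=C(CON2C(C)(C)CCCC2(C)C)CC[C@H]1C(C)C)COCc1ccc(OC)cc1 | intermediate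
14 | allylic alcohol (C7′–OH, side chain OPMB) | CCOC(=O)/C(=C/[C@H]1C=C(CO)CC[C@H]1C(C)C)COCc1ccc(OC)cc1 | intermediate
15 | diol ethyl ester | CCOC(=O)/C(=C/[C@H]1C=C(CO)CC[C@H]1C(C)C)CO | intermediate
16 | bis(tert-butyldimethylsilyl) ether ethyl ester | CCOC(=O)/C(=C/[C@H]1C=C(CO[Si](C)(C)C(C)(C)C)CC[C@H]1C(C)C)CO[Si](C)(C)C(C)(C)C | intermediate
17 | fragment 2 acid (bis-silyl ether) | OC(=O)/C(=C/[C@H]1C=C(CO[Si](C)(C)C(C)(C)C)CC[C@H]1C(C)C)CO[Si](C)(C)C(C)(C)C | intermediate
18 | (acyloxy)methyl pinacol boronate of 17 | CC1(C)OB(COC(=O)/C(=C/[C@H]2C=C(CO[Si](C)(C)C(C)(C)C)CC[C@H]2C(C)C)CO[Si](C)(C)C(C)(C)C)OC1(C)C | intermediate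
19 | (5S)-5-[(1S,2R,5S)-menthyloxy]furan-2(5H)-one | O=C1C=C[C@@H](O[C@H]2C[C@@H](C)CC[C@@H]2C(C)C)O1 | starting material
20 | Diels–Alder adduct, core series (3S,3aS,4S,7R,7aS; all-cis, cis-fused) | CC(C)[C@H]1C=C[C@@H](O[Si](C)(C)C(C)(C)C)[C@H]2C(=O)O[C@H](O[C@H]3C[C@@H](C)CC[C@@H]3C(C)C)[C@@H]12 | intermediate
21 | allylic alcohol, core series (C1–OH cis to lactone) | CC(C)[C@H]1C=C[C@@H](O)[C@H]2C(=O)O[C@H](O[C@H]3C[C@@H](C)CC[C@@H]3C(C)C)[C@@H]12 | intermediate
22 | allylic 2,4,6-triisopropylbenzoate (C1–O trans to lactone) | CC(C)[C@H]1C=C[C@H](OC(=O)c3c(C(C)C)cc(C(C)C)cc3C(C)C)[C@H]2C(=O)O[C@H](O[C@H]3C[C@@H](C)CC[C@@H]3C(C)C)[C@@H]12 | intermediate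
23 | hydroxy lactone (lactol anomer mixture), core series | CC(C)[C@H]1C=C[C@H](OC(=O)c3c(C(C)C)cc(C(C)C)cc3C(C)C)[C@H]2C(=O)OC(O)[C@@H]12 | intermediate
24 | vinyl acid with C1 triisopropylbenzoate | CC(C)[C@H]1C=C[C@H](OC(=O)c2c(C(C)C)cc(C(C)C)cc2C(C)C)[C@@H](C(=O)O)[C@H]1C=C | intermediate
25 | C1-lithiated benzoate, lithium carboxylate | CC(C)[C@H]1C=C[C@]([Li])(OC(=O)c2c(C(C)C)cc(C(C)C)cc2C(C)C)[C@@H](C(=O)[O-])[C@H]1C=C.[Li+] | intermediate (not isolated)
26 | boronate (ate) complex of 25 and 18, dilithium salt | CC(C)[C@H]1C=C[C@@](OC(=O)c2c(C(C)C)cc(C(C)C)cc2C(C)C)([B-]3(COC(=O)/C(=C/[C@H]4C=C(CO[Si](C)(C)C(C)(C)C)CC[C@H]4C(C)C)CO[Si](C)(C)C(C)(C)C)OC(C)(C)C(C)(C)O3)[C@@H](C(=O)[O-])[C@H]1C=C.[Li+].[Li+] | intermediate (not isolated)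
27 | tertiary allylic pinacol boronic ester at C1, lithium carboxylate | CC(C)[C@H]1C=C[C@@](B2OC(C)(C)C(C)(C)O2)(COC(=O)/C(=C/[C@H]3C=C(CO[Si](C)(C)C(C)(C)C)CC[C@H]3C(C)C)CO[Si](C)(C)C(C)(C)C)[C@@H](C(=O)[O-])[C@H]1C=C.[Li+] | intermediate (not isolated)
28 | hydroxy acid (C1–OH trans, C7 cis to C2–CO2H) | CC(C)[C@H]1C=C[C@@](O)(COC(=O)/C(=C/[C@H]2C=C(CO[Si](C)(C)C(C)(C)C)CC[C@H]2C(C)C)CO[Si](C)(C)C(C)(C)C)[C@@H](C(=O)O)[C@H]1C=C | intermediate
29 | 2-(bromomethyl)acrylic acid | C=C(CBr)C(=O)O | starting material
30 | 2-(trimethylsilyl)ethyl 2-(bromomethyl)acrylate | C=C(CBr)C(=O)OCC[Si](C)(C)C | intermediate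
31 | diene ester (ring-closing metathesis precursor) | CC(C)[C@H]1C=C[C@@](O)(COC(=O)/C(=C/[C@H]2C=C(CO[Si](C)(C)C(C)(C)C)CC[C@H]2C(C)C)CO[Si](C)(C)C(C)(C)C)[C@@H](C(=O)OCC(=C)C(=O)OCC[Si](C)(C)C)[C@H]1C=C | intermediate
32 | cis-fused seven-membered lactone with C5=C6 | CC(C)[C@H]1C=C[C@@](O)(COC(=O)/C(=C/[C@H]2C=C(CO[Si](C)(C)C(C)(C)C)CC[C@H]2C(C)C)CO[Si](C)(C)C(C)(C)C)[C@H]2C(=O)OCC(C(=O)OCC[Si](C)(C)C)=C[C@@H]12 | intermediate
33 | protected target (bis-silyl ether, trimethylsilylethyl ester) | CC(C)[C@H]1CC[C@@](O)(COC(=O)/C(=C/[C@H]2C=C(CO[Si](C)(C)C(C)(C)C)CC[C@H]2C(C)C)CO[Si](C)(C)C(C)(C)C)[C@H]2C(=O)OCC(C(=O)OCC[Si](C)(C)C)=C[C@@H]12 | intermediate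
34 | CNP0361406.12 | CC(C)[C@H]1CC[C@@](O)(COC(=O)/C(=C/[C@H]2C=C(CO)CC[C@H]2C(C)C)CO)[C@H]2C(=O)OCC(C(=O)O)=C[C@@H]12 | target

**Totals**

Total step count: 26. Longest linear sequence: 20 steps (steps 1–15, 21, 23–26).

**Steps most likely to fail**

1. Step 21 (Proposed new method). What may go wrong: borylation at the γ-terminus C5 or on the face anti to lithium, loss of configuration of the lithiated species before boron capture, or migration of C1 to C7 with expulsion of the fragment 2 carboxylate. Fallback (known chemistry, no C–C union at C1): it sets out from 21 and returns at 33. Hydrogenation of 21 (H2, Pd/C) gives the saturated hydroxy lactone acetal F1; Dess–Martin oxidation gives the keto lactone acetal F2; Takai–Lombardo methylenation gives the exocyclic methylene lactone acetal F3; dilute HCl gives the hydroxy lactone F4; Wittig methylenation gives the diene acid F5; alkylation with 30 (KHCO3, DMF) gives the triene ester F6; ring-closing metathesis as in step 24 gives the methylene lactone F7. Epoxidation of the exocyclic alkene (m-CPBA) from the convex face, opposite the lactone, gives the spiro-epoxide F8, and opening of F8 at its CH2 carbon by the caesium salt of 17 (Cs2CO3, DMF, 60 °C) gives 33 with the C1 oxygen on the required face.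

2. Step 18. What may go wrong: E2 elimination of the activated allylic carbinol toward the acidic lactone α-hydrogen, or SN2′ attack, instead of SN2 inversion. Fallback (oxidation/reduction instead of substitution): it sets out from 21 and returns at 22. MnO2 oxidation gives the enone F9; reagent-controlled 1,2-reduction with 2-methyl-CBS-oxazaborolidine and catecholborane (the catalyst enantiomer that delivers hydride to the face of the lactone, chosen by trying both) gives the epimeric allylic alcohol F10; acylation with 2,4,6-triisopropylbenzoyl chloride and DMAP, with retention, gives 22.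

3. Step 10. What may go wrong: coupling of the allyl radical at the secondary terminus C2′, or hydrogen abstraction, competing with coupling at C7′. Fallback (ionic instead of radical): it sets out from 11 and returns at 14. Kinetic iodolactonization (iodine, NaHCO3, MeCN/H2O, 0 °C) gives the iodo-β-lactone F11; thermal loss of CO2 from the β-lactone (DMF, 80 °C) gives the allylic iodide F12 with the C1′=C2′ alkene; displacement with CsOAc gives the allylic acetate F13; K2CO3 in ethanol removes the acetate to give 14.

**Further compounds**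

F1 | step 21 | saturated hydroxy lactone acetal, core series | CC(C)[C@H]1CC[C@@H](O)[C@H]2C(=O)O[C@H](O[C@H]3C[C@@H](C)CC[C@@H]3C(C)C)[C@@H]12
F2 | step 21 | keto lactone acetal, core series | CC(C)[C@H]1CCC(=O)[C@H]2C(=O)O[C@H](O[C@H]3C[C@@H](C)CC[C@@H]3C(C)C)[C@@H]12
F3 | step 21 | exocyclic methylene lactone acetal, core series | CC(C)[C@H]1CCC(=C)[C@H]2C(=O)O[C@H](O[C@H]3C[C@@H](C)CC[C@@H]3C(C)C)[C@@H]12
F4 | step 21 | hydroxy lactone with C1=CH2, core series | CC(C)[C@H]1CCC(=C)[C@H]2C(=O)OC(O)[C@@H]12
F5 | step 21 | diene acid (C1=CH2, C2–CO2H, C3–vinyl) | CC(C)[C@H]1CCC(=C)[C@@H](C(=O)O)[C@H]1C=C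
F6 | step 21 | triene ester of F5 with 30 | CC(C)[C@H]1CCC(=C)[C@@H](C(=O)OCC(=C)C(=O)OCC[Si](C)(C)C)[C@H]1C=C
F7 | step 21 | seven-membered lactone with C1=CH2 | CC(C)[C@H]1CCC(=C)[C@H]2C(=O)OCC(C(=O)OCC[Si](C)(C)C)=C[C@@H]12
F8 | step 21 | spiro-epoxide at C1 (oxygen trans to the lactone carbonyl) | CC(C)[C@H]1CC[C@@]2(CO2)[C@H]3C(=O)OCC(C(=O)OCC[Si](C)(C)C)=C[C@@H]13
F9 | step 18 | enone (C1 ketone, C5=C6), core series | CC(C)[C@H]1C=CC(=O)[C@H]2C(=O)O[C@H](O[C@H]3C[C@@H](C)CC[C@@H]3C(C)C)[C@@H]12
F10 | step 18 | allylic alcohol epimeric with 21 at C1 | CC(C)[C@H]1C=C[C@H](O)[C@H]2C(=O)O[C@H](O[C@H]3C[C@@H](C)CC[C@@H]3C(C)C)[C@@H]12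
F11 | step 10 | iodo-β-lactone from 11 | CCOC(=O)/C(=C/[C@H]1[C@H]2C(=O)O[C@@]2(CI)CC[C@H]1C(C)C)COCc1ccc(OC)cc1
F12 | step 10 | allylic iodide (C7′–I) | CCOC(=O)/C(=C/[C@H]1C=C(CI)CC[C@H]1C(C)C)COCc1ccc(OC)cc1
F13 | step 10 | allylic acetate (C7′–OAc) | CCOC(=O)/C(=C/[C@H]1C=C(COC(C)=O)CC[C@H]1C(C)C)COCc1ccc(OC)cc1
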